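Late in the oak run is where I take your quick number from, at its last two readings. These are the flasks, the readings and what you ask:

| flask | free monomer | protic impurity | pre-initiator | remark | time |
|---|---|---|---|---|---|
| oak | 0.83 M | 0.056 M | 41 mM | run made earlier |  |
| dusk | 0.83 M | 0.0830 M | 41 mM |  | 10 min |
| spring | 0.40 M | 0.0830 M | 41 mM |  | 10 min |

- oak (time / min: monomer in chains / %, free monomer / %): 0.500: 0.4, 98.4; 0.667: 0.5, 97.6; 1.00: 0.2, 96.0; 1.50: 1.8, 94.6; 2.50: 4.3, 90.4; 4.00: 10.6, 83.1; 6.00: 20.1, 73.9

(standard deviation of a reading: 0.3 percentage points)

1. which of the two ends with the longer chains by the average number of monomer units in a chain (chains begun, living or dead) ("neither" if they lie within 10%) (dusk / spring / neither)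
2. average number of monomer units in a chain (chains begun, living or dead) at the end, dusk
3. average number of monomer units in a chain (chains begun, living or dead) at the end, spring

- the average divides the monomer in chains by the number of chains begun, living and dead together
- the earlier runs do not show the number of chains; that part of a forecast is a guess
- no earlier run changes the charge of protic impurity; that part of a forecast is a guess

1. Between 4.00 min and 6.00 min, oak gives 0.0605 min⁻¹ for g, the share of the free monomer present that enters chains each minute. This treats growth as pseudo-first-order in free monomer. It is a reading with the scatter of 0.3 percentage points, and holding it to the end in both flasks is my assumption.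

2. At 6.00 min, oak's two columns fall short of the charge by 6.00%, and its protic impurity is 6.75% of the free monomer. I therefore guess one free monomer lost per protic impurity. That leaves a usable share u of 90.0% in dusk and 79.2% in spring.

3. I start both flasks from oak's 20.1% in chains at 6.00 min and let the usable remainder decay at g until 10 min. My estimate for dusk is 35.1% in chains, or 0.292 M. My estimate for spring is 32.8%, or 0.131 M.

4. The pre-initiator charge is the same, so I guess equal numbers of chains. On that guess I expect dusk to have the longer chains, by a factor of 2.23.

Your forecast also says dusk, at 7.5 against 2.8, a factor of 2.68, which is larger than mine. On the number of chains it says “Chains begun are a guess”.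

    free monomer + initiator → living end + monomer in chains (k = 0.900 L mol⁻¹ min⁻¹)
    free monomer + living end → monomer in chains + living end, rate k2*[living end]*[free monomer] (k = 3.90 L mol⁻¹ min⁻¹)
    pre-initiator ⇌ initiator (K = 0.570, k = 0.270 min⁻¹)
    protic impurity + free monomer → quenched substrate (k = 0.730 L mol⁻¹ min⁻¹)
    2 living end → dead end (k = 5.30 L mol⁻¹ min⁻¹)

Dusk ends at 10.0 and spring at 5.36, a factor of 1.87. Counting living ends plus two per dead end, dusk has begun 0.0280 M of chains and spring 0.0200 M. Dusk holds 33.9% in chains against my 35.1%. Carrying g on from dusk's 56.2% of free monomer to the same flask read at 15 min gives 48.6% in chains, and that flask holds 46.1%.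

The numbers in the tables were generated by integration from invented constants; scatter was added.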